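**Strategy.** The route rests on disconnecting ring C of the (2S)-flavanone at C3–C4 and O1–C2. This divides the target into a salicylaldehyde (ring A carrying the future C4 as a formyl group on C4a and the O1 phenol ortho to it on C8a) and an arylacetylene that supplies C2, C3 and ring B. In one flask, phenol-directed rhodium hydroacylation of the alkyne forges C3–C4 to give a 2'-hydroxychalcone, and a cinchona thiourea then closes it by a chalcone-isomerase-like oxa-Michael addition that forms O1–C2 and sets C2. The precursor is 2-hydroxy-4,5,6-trimethoxy-3-prenylbenzaldehyde, whose single free phenol both directs the metal and closes the ring.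

Key step: step 4

Assumption: flavanone numbering is used (O1, C2–C4, C4a, C5–C8, C8a; ring B primed). The route is written for the thiourea pseudoenantiomer that favours the (2S) series.

Step 1
Reactants: 1 3,4,5-trimethoxyphenol; 2 prenyl bromide (1-bromo-3-methylbut-2-ene)
Product: 3 3,4,5-trimethoxy-2-(3-methylbut-2-en-1-yl)phenol
Conditions: NaH (1.05 equiv), toluene, 0 °C to rt
Reagents that add atoms: none
Why: Ortho C-alkylation of a phenoxide: the sodium phenoxide, a tight ion pair in non-polar toluene, should attack prenyl bromide through the ring carbon next to oxygen rather than through oxygen, and since both ortho positions of 1 are equivalent only one C-prenyl isomer can form.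

Step 2
Reactants: 3 3,4,5-trimethoxy-2-(3-methylbut-2-en-1-yl)phenol
Product: 4 2-hydroxy-4,5,6-trimethoxy-3-(3-methylbut-2-en-1-yl)benzaldehyde
Conditions: MgCl2, Et3N, (CH2O)n, MeCN, reflux; 1 M HCl work-up
Reagents that add atoms: paraformaldehyde (reacting as formaldehyde), C=O
Why: Casnati–Skattebøl ortho-formylation: the magnesium phenoxide delivers formaldehyde to the only free ring position, which is ortho to the hydroxyl, and a second formaldehyde oxidises the hydroxymethyl intermediate by hydride transfer, under basic conditions that spare the prenyl alkene.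

Step 3
Reactants: 5 4-ethynylphenol
Product: 6 1-ethynyl-4-(methoxymethoxy)benzene
Conditions: MOMCl, i-Pr2NEt, CH2Cl2, 0 °C to rt
Reagents that add atoms: chloromethyl methyl ether (MOMCl), COCCl
Why: Williamson-type O-alkylation of the phenol (far more acidic than the alkyne C–H) gives the MOM acetal, which masks the ring B hydroxyl so that it can neither bind the rhodium catalyst nor promote a quinone-methide-type opening of the later flavanone.

Step 4
Reactants: 4 2-hydroxy-4,5,6-trimethoxy-3-(3-methylbut-2-en-1-yl)benzaldehyde; 6 1-ethynyl-4-(methoxymethoxy)benzene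
Product: 8 (2S)-5,6,7-trimethoxy-2-[4-(methoxymethoxy)phenyl]-8-(3-methylbut-2-en-1-yl)chroman-4-one, via 2'-hydroxychalcone 7 (not isolated)
Conditions: [Rh(cod)Cl]2 (2.5 mol %), Fe(C5H4PPh2)2 (dppf, 5 mol %), Na2CO3 (10 mol %), toluene, 40 °C; then quinidine- or quinine-derived 1-[3,5-bis(trifluoromethyl)phenyl]-3-(6'-methoxy-9-epi-cinchonan-9-yl)thiourea (10 mol %, pseudoenantiomer giving the drawn configuration), 0 °C to rt
Reagents that add atoms: none
Why: The monovalent rhodium phenoxide of 4 inserts into the formyl C–H bond to give a five-membered acyl hydride chelate of trivalent rhodium, syn-hydrometalation of alkyne 6 places the metal on the terminal carbon, and C–C reductive elimination forges C3–C4 to give (E)-chalcone 7; the thiourea added next binds the enone carbonyl by double hydrogen bonding while its quinuclidine nitrogen activates the 2'-phenol, which adds to C2 to form O1–C2. The closest known reactions are the salicylaldehyde-directed rhodium hydroacylation of alkynes with in-flask oxa-Michael closure to chroman-4-ones, and the cinchona-thiourea cyclisation of 2'-hydroxychalcones that mimics chalcone isomerase. Ring C closes in the 6-endo-trig mode. The C2 stereocentre is set under catalyst control: the thiourea-bound enone exposes one face of the (E)-alkene to the tethered phenol so that the (2S) configuration should result. The step needs acylation at the terminal alkyne carbon, which the steric bias of the terminal arylalkyne in the hydrometalation should secure, and a single direction of ring closure, which is secured because the other ortho oxygen of ring A is a methyl ether. The trisubstituted prenyl alkene is too hindered to insert, and the MOM ether is inert to both catalysts.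

Step 5
Reactants: 8 (2S)-5,6,7-trimethoxy-2-[4-(methoxymethoxy)phenyl]-8-(3-methylbut-2-en-1-yl)chroman-4-one
Product: 10 (2S)-5-hydroxy-2-(4-hydroxyphenyl)-6,7-dimethoxy-8-(3-methylbut-2-en-1-yl)chroman-4-one, via 5-hydroxy MOM ether 9 (not isolated)
Conditions: MgI2·OEt2, THF, 60 °C; then 3 M HCl, MeOH, rt
Reagents that add atoms: none
Why: Chelation-controlled ether cleavage: magnesium bridges the C4 carbonyl and the peri C5 methoxy oxygen so that iodide should demethylate only that ether by SN2 (the C6 and C7 ethers and the prenyl alkene are not activated), and acid-catalysed acetal methanolysis then frees the C4' phenol, with no base present that could open ring C and scramble C2.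

Compound list
1 | 3,4,5-trimethoxyphenol | COc1cc(O)cc(OC)c1OC | starting material
2 | prenyl bromide (1-bromo-3-methylbut-2-ene) | CC(C)=CCBr | starting material
3 | 3,4,5-trimethoxy-2-(3-methylbut-2-en-1-yl)phenol | COc1cc(O)c(CC=C(C)C)c(OC)c1OC | intermediate
4 | 2-hydroxy-4,5,6-trimethoxy-3-(3-methylbut-2-en-1-yl)benzaldehyde | COc1c(OC)c(C=O)c(O)c(CC=C(C)C)c1OC | intermediate
5 | 4-ethynylphenol | C#Cc1ccc(O)cc1 | starting material
6 | 1-ethynyl-4-(methoxymethoxy)benzene | C#Cc1ccc(OCOC)cc1 | intermediate
7 | (E)-1-[2-hydroxy-4,5,6-trimethoxy-3-(3-methylbut-2-en-1-yl)phenyl]-3-[4-(methoxymethoxy)phenyl]prop-2-en-1-one (2'-hydroxychalcone, not isolated) | COc1c(OC)c(C(=O)/C=C/c2ccc(OCOC)cc2)c(O)c(CC=C(C)C)c1OC | intermediate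
8 | (2S)-5,6,7-trimethoxy-2-[4-(methoxymethoxy)phenyl]-8-(3-methylbut-2-en-1-yl)chroman-4-one | COc1c(OC)c2c(c(CC=C(C)C)c1OC)O[C@H](c1ccc(OCOC)cc1)CC2=O | intermediate
9 | (2S)-5-hydroxy-6,7-dimethoxy-2-[4-(methoxymethoxy)phenyl]-8-(3-methylbut-2-en-1-yl)chroman-4-one (not isolated) | COc1c(O)c2c(c(CC=C(C)C)c1OC)O[C@H](c1ccc(OCOC)cc1)CC2=O | intermediate
10 | (2S)-5-hydroxy-2-(4-hydroxyphenyl)-6,7-dimethoxy-8-(3-methylbut-2-en-1-yl)chroman-4-one | COc1c(O)c2c(c(CC=C(C)C)c1OC)O[C@H](c1ccc(O)cc1)CC2=O | target

Total step count: 5
Longest linear sequence: 4 steps (steps 1, 2, 4 and 5; step 3 prepares the alkyne in a side branch)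

Steps most likely to fail

Step 4. The alkyne may insert in the branched sense or oligomerise on rhodium. The ring closure may show poor facial selectivity, or lose enantiomeric purity through reversible opening of ring C. The fallback sets out from 4 and comes back at 8; it builds the chalcone by aldol chemistry and secures the configuration by resolution. Aldehyde 4 is treated with MeMgBr (THF, 0 °C) to give the carbinol 2-(1-hydroxyethyl)-3,4,5-trimethoxy-6-(3-methylbut-2-en-1-yl)phenol F1. Oxidation (MnO2, CH2Cl2) gives the acetophenone 1-[2-hydroxy-4,5,6-trimethoxy-3-(3-methylbut-2-en-1-yl)phenyl]ethanone F2. Claisen–Schmidt condensation of F2 with commercial 4-(methoxymethoxy)benzaldehyde (KOH, EtOH) gives chalcone 7, which NaOAc in refluxing EtOH closes to the racemic flavanone F3. Kinetic resolution by asymmetric transfer hydrogenation ([Cp*RhCl((R,R)-TsDPEN)], HCO2H/Et3N, EtOAc, rt, stopped near half conversion) follows. The (R,R) catalyst delivers hydride to give a 4R carbinol, so it should consume the (2R) enantiomer as the cis-(2R,4R)-flavan-4-ol F4 and leave (2S)-8.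

Step 5. The Lewis acid may open and reclose ring C and so erode the configuration at C2. Hydrogen halide may add to the prenyl alkene, or a second methyl ether may be cleaved. The fallback sets out from 4 and comes back at 10; it exchanges the C5 methyl ether for an acetal before the stereocentre exists. Aldehyde 4 is demethylated ortho to the formyl group (MgI2·OEt2, THF, 60 °C) to give 2,6-dihydroxy-3,4-dimethoxy-5-(3-methylbut-2-en-1-yl)benzaldehyde F5. One equivalent of MOMCl with i-Pr2NEt should protect the less hindered, methoxy-flanked hydroxyl and leave the hydroxyl between the formyl and prenyl groups free, giving 2-hydroxy-4,5-dimethoxy-6-(methoxymethoxy)-3-(3-methylbut-2-en-1-yl)benzaldehyde F6. The conditions of step 4 with alkyne 6 then lead through the bis-MOM 2'-hydroxychalcone F7 to (2S)-6,7-dimethoxy-5-(methoxymethoxy)-2-[4-(methoxymethoxy)phenyl]-8-(3-methylbut-2-en-1-yl)chroman-4-one F8. Acidic methanolysis alone (3 M HCl, MeOH, rt) then frees both phenols to give 10.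

Step 1. O-alkylation to the prenyl ether, double C-prenylation or acid-induced chroman formation on work-up may compete with the desired mono C-prenylation. The fallback sets out from 1 and comes back at 3; it introduces the side chain by sigmatropic rearrangement and metathesis. Phenol 1 is O-allylated (allyl bromide, K2CO3, acetone, reflux) to 5-(allyloxy)-1,2,3-trimethoxybenzene F9. Aromatic Claisen rearrangement (N,N-diethylaniline, 190 °C) gives 2-allyl-3,4,5-trimethoxyphenol F10. Cross-metathesis with excess 2-methyl-2-butene (second-generation Grubbs catalyst, CH2Cl2, 40 °C) converts the allyl into the prenyl group of 3.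

Further compounds
F1 | step 4 | 2-(1-hydroxyethyl)-3,4,5-trimethoxy-6-(3-methylbut-2-en-1-yl)phenol (racemic) | COc1c(OC)c(C(C)O)c(O)c(CC=C(C)C)c1OC
F2 | step 4 | 1-[2-hydroxy-4,5,6-trimethoxy-3-(3-methylbut-2-en-1-yl)phenyl]ethanone | COc1c(OC)c(C(C)=O)c(O)c(CC=C(C)C)c1OC
F3 | step 4 | racemic 5,6,7-trimethoxy-2-[4-(methoxymethoxy)phenyl]-8-(3-methylbut-2-en-1-yl)chroman-4-one | COc1c(OC)c2c(c(CC=C(C)C)c1OC)OC(c1ccc(OCOC)cc1)CC2=O
F4 | step 4 | (2R,4R)-5,6,7-trimethoxy-2-[4-(methoxymethoxy)phenyl]-8-(3-methylbut-2-en-1-yl)chroman-4-ol (cis) | COc1c(OC)c2c(c(CC=C(C)C)c1OC)O[C@@H](c1ccc(OCOC)cc1)C[C@H]2O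
F5 | step 5 | 2,6-dihydroxy-3,4-dimethoxy-5-(3-methylbut-2-en-1-yl)benzaldehyde | COc1c(O)c(C=O)c(O)c(CC=C(C)C)c1OC
F6 | step 5 | 2-hydroxy-4,5-dimethoxy-6-(methoxymethoxy)-3-(3-methylbut-2-en-1-yl)benzaldehyde | COc1c(OCOC)c(C=O)c(O)c(CC=C(C)C)c1OC
F7 | step 5 | (E)-1-[2-hydroxy-4,5-dimethoxy-6-(methoxymethoxy)-3-(3-methylbut-2-en-1-yl)phenyl]-3-[4-(methoxymethoxy)phenyl]prop-2-en-1-one | COc1c(OCOC)c(C(=O)/C=C/c2ccc(OCOC)cc2)c(O)c(CC=C(C)C)c1OC
F8 | step 5 | (2S)-6,7-dimethoxy-5-(methoxymethoxy)-2-[4-(methoxymethoxy)phenyl]-8-(3-methylbut-2-en-1-yl)chroman-4-one | COc1c(OCOC)c2c(c(CC=C(C)C)c1OC)O[C@H](c1ccc(OCOC)cc1)CC2=O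
F9 | step 1 | 5-(allyloxy)-1,2,3-trimethoxybenzene | COc1cc(OCC=C)cc(OC)c1OC
F10 | step 1 | 2-allyl-3,4,5-trimethoxyphenol | COc1cc(O)c(CC=C)c(OC)c1OC
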